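**Retrosynthetic overview**
- The C2–C1' bond is cut last: the target comes from 5,6-dimethoxychromone and 1,2,3,5-tetramethoxybenzene, whose two ring C–H positions are equivalent, by a new metal-free oxidative C2–H arylation.
- The pyranone ring (ring C) is closed before that, from 6-hydroxy-2,3-dimethoxyacetophenone and a one-carbon amide acetal.
- The 1,2,3,4-substitution pattern of ring A is set by directed ortho-metalation of MOM-protected 3,4-dimethoxyphenol between its two oxygen groups, followed by acetylation.
- Ring B comes from 3,4,5-trimethoxyphenol by O-methylation.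
- Ring order: rings A and B are bought as phenols, ring C is built on ring A, and ring B is attached last.

Assumption: the target has no stereocentre and no stereogenic double bond, so the "single enantiomer" is the achiral compound itself. The only stereocentre in the route (C2 of 11) forms as a racemate and is destroyed in the same flask.

**Step 1**
Reactants: 1 3,4,5-trimethoxyphenol
Product: 2 1,2,3,5-tetramethoxybenzene
Conditions: MeI, K2CO3, acetone, reflux
Reagents that add atoms: iodomethane, CI
Why: Williamson O-methylation of an unhindered phenol is clean and gives the symmetric arene whose two C–H positions are equivalent.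

**Step 2**
Reactants: 3 3,4-dimethoxyphenol
Product: 4 1,2-dimethoxy-4-(methoxymethoxy)benzene
Conditions: MOMCl, i-Pr2NEt, CH2Cl2, 0 °C → rt
Reagents that add atoms: chloromethyl methyl ether, COCCl
Why: Standard MOM protection (O-alkylation) masks the phenol and installs a strong directing group for ortho-metalation.

**Step 3**
Reactants: 4 1,2-dimethoxy-4-(methoxymethoxy)benzene
Product: 6 1-[2,3-dimethoxy-6-(methoxymethoxy)phenyl]ethanone, via aryllithium 5 (not isolated)
Conditions: n-BuLi, TMEDA, THF, 0 °C; then MeC(O)N(OMe)Me, −78 °C → rt; H2O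
Reagents that add atoms: N-methoxy-N-methylacetamide, CC(=O)N(C)OC
Why: Directed ortho-metalation takes place at the position flanked by OMOM and OMe (cooperative 1,3-direction), and Weinreb ketone synthesis stops at the ketone through the stable chelated tetrahedral adduct.

**Step 4**
Reactants: 6 1-[2,3-dimethoxy-6-(methoxymethoxy)phenyl]ethanone
Product: 7 1-(6-hydroxy-2,3-dimethoxyphenyl)ethanone
Conditions: conc. HCl (cat.), MeOH, 50 °C
Reagents that add atoms: none
Why: Acid-catalysed methanolysis of the MOM acetal frees the phenol, while aryl methyl ethers and the ketone are inert under these mild conditions.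

**Step 5**
Reactants: 7 1-(6-hydroxy-2,3-dimethoxyphenyl)ethanone
Product: 9 5,6-dimethoxy-4H-chromen-4-one, via enaminone 8 (not isolated)
Conditions: Me2NCH(OMe)2, PhMe, 100 °C; evaporate; then conc. HCl, CH2Cl2, 40 °C
Reagents that add atoms: N,N-dimethylformamide dimethyl acetal, COC(OC)N(C)C
Why: Amide-acetal condensation at the acetyl methyl gives the enaminone, and acid then drives intramolecular oxa-Michael addition of the phenol with loss of dimethylamine (the enaminone chromone synthesis).

**Step 6**
Reactants: 9 5,6-dimethoxy-4H-chromen-4-one; 2 1,2,3,5-tetramethoxybenzene (2.0 equiv)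
Product: 13 5,6-dimethoxy-2-(2,3,4,6-tetramethoxyphenyl)-4H-chromen-4-one (5,6,2',3',4',6'-hexamethoxyflavone), via silyloxybenzopyrylium triflate 10 (not isolated), via silyl enol ether 11 (not isolated), via silyloxyflavylium salt 12 (not isolated)
Conditions: TMSOTf, 2,6-di-tert-butylpyridine, CH2Cl2, −20 °C → rt; then DDQ, 0 °C → rt; H2O
Reagents that add atoms: none
Why: Proposed new method: TMSOTf O-silylates chromone 9 to the 4-silyloxybenzopyrylium ion 10, whose C2 is attacked in a Friedel–Crafts step by the strongly nucleophilic C–H position of 2 (the hindered pyridine takes the proton and leaves silyl enol ether 11), and DDQ then abstracts the doubly activated C2 hydride to give silyloxyflavylium 12, which loses its silyl group on water quench, so the C2–C1' bond and the flavone oxidation level form in one flask without a metal and the racemic C2 centre of 11 is erased; the closest known reaction types are conjugate additions of silyl enol ethers and allyl metals to 4-silyloxybenzopyrylium salts, DDQ dehydrogenation of silyl enol ethers, and Pd-catalysed C–H/C–H coupling of chromones with arenes.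

**Compound list**
1 | 3,4,5-trimethoxyphenol | COc1cc(O)cc(OC)c1OC | starting material
2 | 1,2,3,5-tetramethoxybenzene | COc1cc(OC)cc(OC)c1OC | intermediate
3 | 3,4-dimethoxyphenol | COc1ccc(O)cc1OC | starting material
4 | 1,2-dimethoxy-4-(methoxymethoxy)benzene | COCOc1ccc(OC)c(OC)c1 | intermediate
5 | [2,3-dimethoxy-6-(methoxymethoxy)phenyl]lithium | [Li]c1c(OCOC)ccc(OC)c1OC | intermediate
6 | 1-[2,3-dimethoxy-6-(methoxymethoxy)phenyl]ethanone | CC(=O)c1c(OCOC)ccc(OC)c1OC | intermediate
7 | 1-(6-hydroxy-2,3-dimethoxyphenyl)ethanone | CC(=O)c1c(O)ccc(OC)c1OC | intermediate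
8 | (E)-3-(dimethylamino)-1-(6-hydroxy-2,3-dimethoxyphenyl)prop-2-en-1-one | CN(C)/C=C/C(=O)c1c(O)ccc(OC)c1OC | intermediate
9 | 5,6-dimethoxy-4H-chromen-4-one | COc1ccc2occc(=O)c2c1OC | intermediate
10 | 5,6-dimethoxy-4-(trimethylsilyloxy)chromenylium trifluoromethanesulfonate | C[Si](C)(C)Oc1cc[o+]c2ccc(OC)c(OC)c12.[O-]S(=O)(=O)C(F)(F)F | intermediate
11 | rac-[5,6-dimethoxy-2-(2,3,4,6-tetramethoxyphenyl)-2H-chromen-4-yl]oxy(trimethyl)silane (C2 racemic) | COc1cc(OC)c(C2C=C(O[Si](C)(C)C)c3c(OC)c(OC)ccc3O2)c(OC)c1OC | intermediate
12 | 5,6-dimethoxy-2-(2,3,4,6-tetramethoxyphenyl)-4-(trimethylsilyloxy)chromenylium 2,3-dichloro-5,6-dicyano-4-hydroxyphenolate | COc1cc(OC)c(-c2cc(O[Si](C)(C)C)c3c(OC)c(OC)ccc3[o+]2)c(OC)c1OC.[O-]c1c(Cl)c(Cl)c(O)c(C#N)c1C#N | intermediate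
13 | 5,6-dimethoxy-2-(2,3,4,6-tetramethoxyphenyl)-4H-chromen-4-one (5,6,2',3',4',6'-hexamethoxyflavone), achiral | COc1cc(OC)c(-c2cc(=O)c3c(OC)c(OC)ccc3o2)c(OC)c1OC | target

**Totals**
Total step count: 6. Longest linear sequence: 5 steps (steps 2, 3, 4, 5, 6, from 3 to 13). Step 1 is a one-step side branch that joins at step 6.

**Three steps most likely to fail, with fallbacks**

Step 6 (the proposed new step). The 5-methoxy group makes ion 10 less electrophilic, the arene could add twice, and DDQ could give adducts with 11 instead of taking the hydride. The fallback uses only known chemistry and sets out from 2 and 7. Vilsmeier–Haack formylation of 2 (POCl3, DMF, then aqueous NaOAc) gives 2,3,4,6-tetramethoxybenzaldehyde F1. Claisen–Schmidt condensation of F1 with 7 (KOH, EtOH, rt) gives (E)-1-(6-hydroxy-2,3-dimethoxyphenyl)-3-(2,3,4,6-tetramethoxyphenyl)prop-2-en-1-one F2. Oxidative cyclisation of F2 (catalytic I2, DMSO, 120 °C) gives the flavone, so the fallback comes back to the route at 13.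

Step 3. Aryllithium 5 may deprotonate the Weinreb amide instead of adding to it, which would return 4. The fallback sets out from 4 and builds the acetyl group in two carbon stages. Lithiation as before gives 5, which is trapped with DMF to give 2,3-dimethoxy-6-(methoxymethoxy)benzaldehyde F3. Addition of MeMgBr (THF, 0 °C) gives racemic 1-[2,3-dimethoxy-6-(methoxymethoxy)phenyl]ethanol F4. Dess–Martin oxidation (CH2Cl2, rt) then gives the ketone, so the fallback comes back at 6.

Step 5. The acetyl group of 7 sits between two ortho substituents, so the amide-acetal condensation may be slow, and the phenol may be O-methylated by the reagent. The fallback sets out from 7 and uses a Claisen formylation instead. Treatment with NaH and ethyl formate (THF, 0 °C → rt), then acidification, gives racemic 2-hydroxy-5,6-dimethoxychroman-4-one F5. Dehydration (conc. HCl, AcOH, 60 °C) gives the chromone, so the fallback comes back at 9.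

**Further compounds**
F1 | step 6 | 2,3,4,6-tetramethoxybenzaldehyde | COc1cc(OC)c(C=O)c(OC)c1OC
F2 | step 6 | (E)-1-(6-hydroxy-2,3-dimethoxyphenyl)-3-(2,3,4,6-tetramethoxyphenyl)prop-2-en-1-one | COc1cc(OC)c(/C=C/C(=O)c2c(O)ccc(OC)c2OC)c(OC)c1OC
F3 | step 3 | 2,3-dimethoxy-6-(methoxymethoxy)benzaldehyde | COCOc1ccc(OC)c(OC)c1C=O
F4 | step 3 | rac-1-[2,3-dimethoxy-6-(methoxymethoxy)phenyl]ethanol | CC(O)c1c(OCOC)ccc(OC)c1OC
F5 | step 5 | rac-2-hydroxy-5,6-dimethoxychroman-4-one | O=C1CC(O)Oc2ccc(OC)c(OC)c12
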